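**Retrosynthetic overview**

- The ester C–O bond is made last (Steglich), joining 19-(furan-2-yl)nonadeca-5,7-diynoic acid and 21-(furan-2-yl)henicosa-14,16-diyn-1-ol.
- Each 1,3-diyne is cut at its central sp–sp bond (Cadiot–Chodkiewicz). The furan-bearing partner is always the terminal alkyne, so no furan meets an electrophilic bromine source.
- The strategy rests on furan A, the ring on C19 of the acyl chain: it is 2-monosubstituted and its ring carbons C3 and C4 bear only hydrogen. The C3–C4 bond is therefore made by ring-closing metathesis of two vinyl groups held on a mixed acrolein acetal of a bromo allylic alcohol, and loss of ethanol then aromatises the ring.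
- Ring order: furan A is the only ring built (step 4, before any alkyne exists). Furan B, on C21 of the alkoxy chain, is bought as furan and alkylated through 2-furyllithium.
- The C13 spacer of the alcohol half comes from prop-2-yn-1-ol and 1-bromododecane, followed by an alkyne zipper isomerisation.

Key step: step 4

Remark on the chemistry: the target has no stereocentre and no stereogenic double bond. The stereocentres of the allylic alcohol, the mixed acetal and the dihydrofuran are carried as mixtures and are erased when ring A aromatises. The conjugated diynes should be kept cold, in the dark and in solution.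

**Route**

Step 1
Reactants: 1 12-bromododecan-1-ol
Product: 2 12-bromododecanal
Conditions: TEMPO (cat.), PhI(OAc)2, CH2Cl2, rt
Reagents that add atoms: none
Why: The TEMPO/PhI(OAc)2 (oxoammonium) oxidation of a primary alcohol should stop at the aldehyde and leave the primary bromide untouched.

Step 2
Reactants: 2 12-bromododecanal; 3 vinylmagnesium bromide
Product: 4 14-bromotetradec-1-en-3-ol (racemic)
Conditions: THF, −78 to 0 °C; aq NH4Cl
Reagents that add atoms: vinylmagnesium bromide, C=C[Mg]Br
Why: Grignard 1,2-addition to the aldehyde is far faster at low temperature than any reaction at the primary bromide; the carbinol centre forms as a racemate and is erased in step 4.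

Step 3
Reactants: 4 14-bromotetradec-1-en-3-ol; 5 acrolein diethyl acetal
Product: 6 14-bromo-3-[(1-ethoxyprop-2-en-1-yl)oxy]tetradec-1-ene (mixture of diastereomers)
Conditions: 5 (excess), PPTS (cat.), toluene, 45 °C, reduced pressure (−EtOH); Et3N quench
Reagents that add atoms: acrolein diethyl acetal, C=CC(OCC)OCC
Why: PPTS-catalysed transacetalisation through the ethoxy-substituted allyl oxocarbenium ion is driven by removal of ethanol, and excess 5 suppresses double exchange; the new acetal centre is uncontrolled and irrelevant.

Step 4
Reactants: 6 14-bromo-3-[(1-ethoxyprop-2-en-1-yl)oxy]tetradec-1-ene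
Product: 8 2-(11-bromoundecyl)furan, via 2-(11-bromoundecyl)-5-ethoxy-2,5-dihydrofuran 7 (not isolated)
Conditions: second-generation Grubbs catalyst (H2IMes)(PCy3)Cl2Ru=CHPh (5 mol %), CH2Cl2 (0.02 M), 40 °C; then TFA (cat.), rt
Reagents that add atoms: none
Why: The ruthenium benzylidene should exchange onto one terminal vinyl group, add across the other through a ruthenacyclobutane and release ethylene, forming the C3=C4 bond of dihydrofuran 7; TFA then ionises the anomeric ethoxy group to a cyclic oxocarbenium ion, and loss of the proton on the chain-bearing carbon gives the aromatic furan. The closest known reaction type is ring-closing metathesis of mixed allylic acetals of acrolein to 2-alkoxy-2,5-dihydrofurans with acid-promoted aromatisation. Ring A is closed as a five-membered ring by olefin metathesis between two monosubstituted alkenes joined through the O–C–O tether, the seam being C3–C4. No stereocentre is created: the carbinol and acetal centres of 6 both become sp2 carbons, so the diastereomer mixture converges on one product. The step needs ring closure to beat cross-metathesis, which the fast five-membered closure and dilution should secure, and it needs chemoselectivity, which is secured because the two terminal alkenes are the only metathesis-active groups (no alkyne is present yet, and the primary bromide is inert). The position of the side chain is fixed because the carbinol carbon of 4 becomes C2 of the furan.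

Step 5
Reactants: 8 2-(11-bromoundecyl)furan; 9 lithium acetylide–ethylenediamine complex
Product: 10 2-(tridec-12-yn-1-yl)furan
Conditions: DMSO, 15 °C to rt
Reagents that add atoms: lithium acetylide–ethylenediamine complex, [Li+].[C-]#C.NCCN
Why: SN2 displacement of a primary bromide by lithium acetylide in DMSO is a standard terminal-alkyne synthesis, and the furan C–H bonds are not acidic enough to interfere.

Step 6
Reactants: 11 hex-5-ynoic acid; 12 bromine
Product: 13 6-bromohex-5-ynoic acid
Conditions: Br2, aq KOH, 0 °C; then cold dilute HCl to pH 2
Reagents that add atoms: bromine, BrBr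
Why: Hypobromite generated in the flask halogenates the acetylenic C–H of the water-soluble carboxylate salt (hypohalite bromination of a terminal alkyne) to give the 1-bromoalkyne.

Step 7
Reactants: 10 2-(tridec-12-yn-1-yl)furan; 13 6-bromohex-5-ynoic acid
Product: 14 19-(furan-2-yl)nonadeca-5,7-diynoic acid
Conditions: CuCl (cat.), NH2OH·HCl, n-BuNH2, H2O/MeOH/THF, 0 °C to rt (13 added slowly); then cold aq citric acid to pH 3–4
Reagents that add atoms: none
Why: In this Cadiot–Chodkiewicz coupling the copper acetylide of 10 (monovalent copper kept reduced by hydroxylamine) should attack bromoalkyne 13 to form the sp–sp bond, with the furan on the nucleophilic partner and the acid carried as its ammonium carboxylate.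

Step 8
Reactants: 15 furan; 16 1-bromo-4-chlorobutane
Product: 18 2-(4-chlorobutyl)furan, via 2-furyllithium 17 (not isolated)
Conditions: n-BuLi, THF, −78 to 0 °C; then 16, −78 °C to rt
Reagents that add atoms: 1-bromo-4-chlorobutane, BrCCCCCl
Why: α-Lithiation of furan followed by SN2 alkylation should displace bromide selectively over chloride.

Step 9
Reactants: 18 2-(4-chlorobutyl)furan; 9 lithium acetylide–ethylenediamine complex
Product: 19 2-(hex-5-yn-1-yl)furan
Conditions: NaI (cat.), DMSO, rt to 40 °C
Reagents that add atoms: lithium acetylide–ethylenediamine complex, [Li+].[C-]#C.NCCN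
Why: SN2 alkylation of lithium acetylide by the primary chloride, assisted by in situ Finkelstein exchange, should give the terminal alkyne.

Step 10
Reactants: 20 prop-2-yn-1-ol; 21 1-bromododecane
Product: 23 pentadec-2-yn-1-ol, via dilithiated prop-2-yn-1-ol 22 (not isolated)
Conditions: n-BuLi (2 equiv), THF/DMPU, −78 to −20 °C; then 21, to rt; aq NH4Cl
Reagents that add atoms: 1-bromododecane, CCCCCCCCCCCCBr
Why: In the O,C-dianion the acetylide carbon is far more nucleophilic than the alkoxide, so alkylation by the primary bromide should occur on carbon (acetylide alkylation).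

Step 11
Reactants: 23 pentadec-2-yn-1-ol
Product: 24 pentadec-14-yn-1-ol
Conditions: NaH, H2N(CH2)3NH2, 70 °C; then H2O
Reagents that add atoms: none
Why: In the alkyne zipper reaction the amide base moves the triple bond along the chain through allene intermediates until it is trapped irreversibly as the terminal acetylide.

Step 12
Reactants: 24 pentadec-14-yn-1-ol; 25 N-bromosuccinimide
Product: 26 15-bromopentadec-14-yn-1-ol
Conditions: NBS, AgNO3 (cat.), acetone, rt, dark
Reagents that add atoms: N-bromosuccinimide, O=C1CCC(=O)N1Br
Why: Silver-catalysed bromination of a terminal alkyne by NBS proceeds through the silver acetylide and tolerates the free hydroxyl group.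

Step 13
Reactants: 19 2-(hex-5-yn-1-yl)furan; 26 15-bromopentadec-14-yn-1-ol
Product: 27 21-(furan-2-yl)henicosa-14,16-diyn-1-ol
Conditions: CuCl (cat.), NH2OH·HCl, n-BuNH2, H2O/MeOH/THF, 0 °C to rt (26 added slowly)
Reagents that add atoms: none
Why: Cadiot–Chodkiewicz coupling of the copper acetylide of 19 with bromoalkyne 26 should give the unsymmetrical diyne, again with the furan on the non-halogenated partner.

Step 14
Reactants: 14 19-(furan-2-yl)nonadeca-5,7-diynoic acid; 27 21-(furan-2-yl)henicosa-14,16-diyn-1-ol
Product: 28 21-(furan-2-yl)henicosa-14,16-diyn-1-yl 19-(furan-2-yl)nonadeca-5,7-diynoate (target)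
Conditions: DCC, DMAP (cat.), CH2Cl2, 0 °C to rt, dark
Reagents that add atoms: none
Why: Steglich esterification through the O-acylisourea and the acylpyridinium ion joins the halves under neutral conditions that furans and conjugated diynes should tolerate.

**Compound list**

1 | 12-bromododecan-1-ol | OCCCCCCCCCCCCBr | starting material
2 | 12-bromododecanal | O=CCCCCCCCCCCCBr | intermediate
3 | vinylmagnesium bromide | C=C[Mg]Br | starting material
4 | 14-bromotetradec-1-en-3-ol (racemic) | C=CC(O)CCCCCCCCCCCBr | intermediate
5 | acrolein diethyl acetal (3,3-diethoxyprop-1-ene) | C=CC(OCC)OCC | starting material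
6 | 14-bromo-3-[(1-ethoxyprop-2-en-1-yl)oxy]tetradec-1-ene (mixture of diastereomers) | C=CC(OCC)OC(C=C)CCCCCCCCCCCBr | intermediate
7 | 2-(11-bromoundecyl)-5-ethoxy-2,5-dihydrofuran (mixture of diastereomers) | CCOC1C=CC(CCCCCCCCCCCBr)O1 | intermediate
8 | 2-(11-bromoundecyl)furan | BrCCCCCCCCCCCc1ccco1 | intermediate
9 | lithium acetylide–ethylenediamine complex | [Li+].[C-]#C.NCCN | starting material
10 | 2-(tridec-12-yn-1-yl)furan | C#CCCCCCCCCCCCc1ccco1 | intermediate
11 | hex-5-ynoic acid | C#CCCCC(=O)O | starting material
12 | bromine | BrBr | starting material
13 | 6-bromohex-5-ynoic acid | BrC#CCCCC(=O)O | intermediate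
14 | 19-(furan-2-yl)nonadeca-5,7-diynoic acid | OC(=O)CCCC#CC#CCCCCCCCCCCCc1ccco1 | intermediate
15 | furan | c1ccoc1 | starting material
16 | 1-bromo-4-chlorobutane | BrCCCCCl | starting material
17 | 2-furyllithium | [Li]c1ccco1 | intermediate
18 | 2-(4-chlorobutyl)furan | ClCCCCc1ccco1 | intermediate
19 | 2-(hex-5-yn-1-yl)furan | C#CCCCCc1ccco1 | intermediate
20 | prop-2-yn-1-ol | C#CCO | starting material
21 | 1-bromododecane | CCCCCCCCCCCCBr | starting material
22 | dilithiated prop-2-yn-1-ol | [Li]C#CCO[Li] | intermediate
23 | pentadec-2-yn-1-ol | CCCCCCCCCCCCC#CCO | intermediate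
24 | pentadec-14-yn-1-ol | C#CCCCCCCCCCCCCCO | intermediate
25 | N-bromosuccinimide | O=C1CCC(=O)N1Br | starting material
26 | 15-bromopentadec-14-yn-1-ol | BrC#CCCCCCCCCCCCCCO | intermediate
27 | 21-(furan-2-yl)henicosa-14,16-diyn-1-ol | OCCCCCCCCCCCCCC#CC#CCCCCc1ccco1 | intermediate
28 | 21-(furan-2-yl)henicosa-14,16-diyn-1-yl 19-(furan-2-yl)nonadeca-5,7-diynoate | O=C(CCCC#CC#CCCCCCCCCCCCc1ccco1)OCCCCCCCCCCCCCC#CC#CCCCCc1ccco1 | target

**Step count**

Total: 14 steps. Longest linear sequence: 7 steps (steps 1, 2, 3, 4, 5, 7, 14).

**Steps most likely to fail**

1. Step 4 (ring-closing metathesis and aromatisation). Ring closure may lose to intermolecular metathesis or to ruthenium-hydride isomerisation of an allyl unit to an enol ether, the acid-labile acetal may fall apart before it cyclises, and the aromatisation may stall or the acid may degrade the furan. The fallback sets out from 2 and comes back at 8 by a Paal–Knorr closure of the same ring. Aldehyde 2 would be treated with commercial [2-(1,3-dioxolan-2-yl)ethyl]magnesium bromide, BrMgCH2CH2CH(OCH2CH2O), in THF at −78 °C to give 14-bromo-1-(1,3-dioxolan-2-yl)tetradecan-3-ol F1. Dess–Martin periodinane with NaHCO3 in CH2Cl2 should give 14-bromo-1-(1,3-dioxolan-2-yl)tetradecan-3-one F2. TsOH·H2O in wet acetone, then warm toluene, should unmask 15-bromo-4-oxopentadecanal F3, which cyclodehydrates to 8.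

2. Step 7 (coupling with the free acid). Homocoupling and reductive loss of bromine from the bromoalkyne may compete, because the carboxylate salt and the lipophilic alkyne partition into different phases and cross-coupling becomes slow. The fallback sets out from 13 and 27 and comes back at 28 by inverting the order of the last two bond formations. Acid 13 would first be esterified with alcohol 27 (DCC, DMAP, CH2Cl2) to give 21-(furan-2-yl)henicosa-14,16-diyn-1-yl 6-bromohex-5-ynoate F4. This neutral bromoalkyne would then be coupled with alkyne 10 (CuCl, NH2OH·HCl, n-BuNH2, homogeneous THF/MeOH, 0 °C) to give 28 directly.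

3. Step 3 (mixed acetal formation). The exchange is an equilibrium, so incomplete exchange, double exchange to the symmetrical acetal of two molecules of 4, and ionisation or hydrolysis of the product on silica may erode the supply of the metathesis precursor. The fallback sets out from 4 and comes back at 8, building the acetal under basic conditions by a different bond-forming event. Alcohol 4 would add to methoxyallene (1-methoxypropa-1,2-diene) under Pd(OAc)2/1,3-bis(diphenylphosphino)propane/Et3N in MeCN (hydroalkoxylation through a π-allyl complex of divalent palladium) to give 14-bromo-3-[(1-methoxyprop-2-en-1-yl)oxy]tetradec-1-ene F5. The same second-generation Grubbs catalyst should close 2-(11-bromoundecyl)-5-methoxy-2,5-dihydrofuran F6, which loses methanol with catalytic TFA to give 8.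

**Further compounds**

F1 | step 4 | 14-bromo-1-(1,3-dioxolan-2-yl)tetradecan-3-ol | OC(CCC1OCCO1)CCCCCCCCCCCBr
F2 | step 4 | 14-bromo-1-(1,3-dioxolan-2-yl)tetradecan-3-one | O=C(CCC1OCCO1)CCCCCCCCCCCBr
F3 | step 4 | 15-bromo-4-oxopentadecanal | O=CCCC(=O)CCCCCCCCCCCBr
F4 | step 7 | 21-(furan-2-yl)henicosa-14,16-diyn-1-yl 6-bromohex-5-ynoate | O=C(CCCC#CBr)OCCCCCCCCCCCCCC#CC#CCCCCc1ccco1
F5 | step 3 | 14-bromo-3-[(1-methoxyprop-2-en-1-yl)oxy]tetradec-1-ene | C=CC(OC)OC(C=C)CCCCCCCCCCCBr
F6 | step 3 | 2-(11-bromoundecyl)-5-methoxy-2,5-dihydrofuran | COC1C=CC(CCCCCCCCCCCBr)O1
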